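**The question.** 4 questions come down to one: what odds does a substrate molecule have of reaching target rather than leaving by another exit?

| flask | substrate | partner | rival reagent | remark | time |
|---|---|---|---|---|---|
| epsilon | 48 mM | 1.2 equiv | 0.95 equiv | run made earlier |  |
| theta | 48 mM | 1.2 equiv | 0.47 equiv | run made earlier |  |
| blue | 48 mM | 1.20 equiv (fed, over 80 min) | 0.950 equiv | all else is in the flask from the start; the feed brings no volume worth counting | 3.0 h |
| amber | 48 mM | 1.20 equiv | 0.950 equiv | everything together at the start | 3.0 h |
| red | 48 mM (fed, over 80 min) | 1.20 equiv | 0.950 equiv | all else is in the flask from the start; the feed brings no volume worth counting | 3.0 h |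

- epsilon (time / min: target / %): 8.00: 19; 12.0: 22; 20.0: 28; 30.0: 36; 50.0: 45; 80.0: 49; 120: 50
- theta (time / min: target / %): 3.00: 9; 8.00: 19; 15.0: 28; 25.0: 41; 30.0: 43; 40.0: 49; 50.0: 50

(each reading ± 2 percentage points)

- which flask leads in amount of target, in percent of the substrate charged ("all alike" within 1.5 percentage points) (blue / amber / red / all alike)
- how much target is there at the end, in percent of the substrate charged: blue
- how much target is there at the end, in percent of the substrate charged: amber
- how much target is there at the end, in percent of the substrate charged: red



**The plateau.** Epsilon levelled at a reading of 50 %, so with c(partner) as charged the odds were 1.00. Theta, with about half the rival reagent, read 50 % at 50.0 min, its last point, against a reading of 45 % for epsilon at that time, so theta shows no plateau of its own, and less rival reagent went with more target at that time.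

**Both ends.** Epsilon made 19 % in 8.00 min. At even odds, that gave substrate a lifetime of 42.1 min against the other exits, shorter than the feed of 80 min. Their ratio is my dosing number, 1.90. A very short partner feed leaves the odds as they were. A very long one lets partner build up after substrate has left, and target falls as one over the dosing number.

**Joined.** Dividing the odds by one plus that number meets both ends. Blue's target odds, target over other exits (a selectivity factor), were 0.345, which gave 25.6 % target. Amber and red have partner present from the start, so I put both at 50 %. One number was not enough: it cannot separate those two, and it assumes that the other exits run without partner.

**The result.** The forecast said all alike, with blue 49 % (38 % to 53 %), amber 50 % and red 50 %, because “Such a limit should not depend on the order of addition”, whereas I had blue far lower.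

    2 substrate → self-condensation product (k = 7.80 /M/h)
    substrate + rival reagent → side product (k = 30.0 /M/h)
    substrate + partner → target (k = 33.0 /M/h)

Blue gave 29.3 %, which is odds of 0.414 against my 0.345. Amber gave 50.9 %, and red led with 53.9 %, where I had it level with amber. In red at 0.973 h, substrate's half-life by the step to target was 0.47 h, shorter than the 0.64 h by the step to side product. At 3.00 h the target step in red still used substrate at 1.3 times the rate of the side step.

**Second flask.** In the neighbour of red with 0.300 equiv of partner, a quarter of the charge gives odds of 0.250, hence 20.0 % target. The computed flask held 19.6 % target, with 8.25 % substrate remaining.

(The readings stem from a simulated flask for an exercise; scatter was added.)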